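The route rests on the C2–C3 bond of the 3-substituted flavanone (unit 1). C2 is a benzylic methine on the ring A ether oxygen O1, and C3 sits between the C4 ketone and aryl carbon C8'' of the second flavanone. C3 is therefore raised as an aryl(acyl) rhodium carbene that inserts into a benzylic C–H bond of a 4-benzyloxybenzyl ether on the ring A oxygen. One operation closes ring C and sets C2 (catalyst) and, after equilibration, C3. The precursor is an open-chain α-diazo deoxybenzoin assembled from a symmetrical phloroacetophenone tris-ether and 8-iodinated, bis-silylated (2S)-isosakuranetin, which supplies C2''.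

Key step: step 6

Locants: unit 1 is the 3-substituted flavanone (O1, C2, C3, C4; rings A, C, B); unit 2 is the 8-substituted flavanone (double-primed locants; rings D, F, E).
Assumption: (2S)-isosakuranetin, the aglycone of poncirin and didymin, is taken as a commercial, enantiopure starting material.
Assumption: Rh2(S-PTTL)4 is taken as the catalyst enantiomer that delivers 2R in step 6; the sense of induction is not secured by analogy for this ring size, and the mirror-image catalyst would be needed if it proved opposite.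

Step 1
Reactants: 1 2,4,6-trihydroxyacetophenone; 2 4-(benzyloxy)benzyl chloride
Product: 3 1-{2,4,6-tris[(4-benzyloxybenzyl)oxy]phenyl}ethanone
Conditions: 2 (3.3 equiv in all), K2CO3 (5 equiv), n-Bu4NI (0.1 equiv), DMF, 70 °C
Reagents that add atoms: 4-(benzyloxy)benzyl chloride (second and third equivalents of 2 written as two molecules), ClCc1ccc(OCc2ccccc2)cc1.ClCc1ccc(OCc2ccccc2)cc1
Why: Threefold Williamson etherification, in which three molecules of 2 are taken up per molecule of 1, should proceed cleanly because the acetyl group suppresses C-alkylation of the phloroglucinol ring and heating overcomes the hydrogen-bonded ortho hydroxyls; no stereocentre is involved.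

Step 2
Reactants: 4 (2S)-isosakuranetin
Product: 5 (2S)-5,7-bis(tert-butyldimethylsilyloxy)-2-(4-methoxyphenyl)chroman-4-one
Conditions: TBSOTf (2.4 equiv), 2,6-lutidine (3 equiv), CH2Cl2, 0 °C
Reagents that add atoms: tert-butyldimethylsilyl triflate (TBSOTf), CC(C)(C)[Si](C)(C)OS(=O)(=O)C(F)(F)F
Why: Phenol silylation with a silyl triflate and a hindered pyridine base should also cap the chelated 5''-OH without the enolate chemistry that opens ring F, so C2'' from the chiral pool stays untouched; the 5''-O cap steers the next step to C8'' and the 7''-O-silyl group offers no C–H α to oxygen to the later carbene.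

Step 3
Reactants: 5 (2S)-5,7-bis(tert-butyldimethylsilyloxy)-2-(4-methoxyphenyl)chroman-4-one
Product: 6 (2S)-5,7-bis(tert-butyldimethylsilyloxy)-8-iodo-2-(4-methoxyphenyl)chroman-4-one
Conditions: NIS (1.05 equiv), DMF, 23 °C, dark
Reagents that add atoms: N-iodosuccinimide (NIS), O=C1CCC(=O)N1I
Why: Electrophilic aromatic iodination should occur on the trioxygenated ring D rather than the anisyl ring E, and at C8'' because 5-O-capped 5,7-dioxygenated flavonoids are iodinated there and C6'' is flanked by two bulky silyloxy groups; C2'' is not affected.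

Step 4
Reactants: 3 1-{2,4,6-tris[(4-benzyloxybenzyl)oxy]phenyl}ethanone; 6 (2S)-5,7-bis(tert-butyldimethylsilyloxy)-8-iodo-2-(4-methoxyphenyl)chroman-4-one
Product: 8 2-[(2S)-5,7-bis(tert-butyldimethylsilyloxy)-2-(4-methoxyphenyl)-4-oxochroman-8-yl]-1-{2,4,6-tris[(4-benzyloxybenzyl)oxy]phenyl}ethanone, via chlorozinc enolate 7 (not isolated)
Conditions: 3 (2.2 equiv), LiN(SiMe3)2 (2.2 equiv), THF, −78 °C; ZnCl2 (2.3 equiv), −78 → 0 °C; then 6 (1 equiv), Pd2(dba)3 (2.5 mol%), XPhos (10 mol%), 50 °C; aq NH4Cl
Reagents that add atoms: zinc chloride, Cl[Zn]Cl (its zinc and chlorine stand in intermediate 7 only; 8 holds none of them)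
Why: Negishi-type palladium-catalysed α-arylation of a preformed, weakly basic zinc enolate should join the fragments without exposing ring F to a strong base (C2'' retained); the bulky biaryl phosphine serves the di-ortho-substituted iodide and the excess enolate covers proton transfer to the more acidic product.

Step 5
Reactants: 8 the deoxybenzoin from step 4
Product: 9 2-[(2S)-5,7-bis(tert-butyldimethylsilyloxy)-2-(4-methoxyphenyl)-4-oxochroman-8-yl]-2-diazo-1-{2,4,6-tris[(4-benzyloxybenzyl)oxy]phenyl}ethanone
Conditions: p-ABSA (1.5 equiv), DBU (1.5 equiv), anhydrous MeCN, 0 °C; used without storage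
Reagents that add atoms: 4-acetamidobenzenesulfonyl azide (p-ABSA), CC(=O)Nc1ccc(cc1)S(=O)(=O)N=[N+]=[N-]
Why: Regitz diazo transfer should take place only at the methylene activated by both aryl and acyl groups, since the ring F methylene is several pK units less acidic and stays protonated at 0 °C, so C2'' is not endangered; the absence of water keeps the aryl silyl ethers intact towards the amidine base.

Step 6
Reactants: 9 the α-aryl-α-diazoketone from step 5
Product: 11 (2R,3S)-3-[(2S)-5,7-bis(tert-butyldimethylsilyloxy)-2-(4-methoxyphenyl)-4-oxochroman-8-yl]-5,7-bis[(4-benzyloxybenzyl)oxy]-2-(4-benzyloxyphenyl)chroman-4-one, via 2,3-cis insertion product 10 (not isolated)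
Conditions: Rh2(S-PTTL)4 (dirhodium tetrakis[N-phthaloyl-(S)-tert-leucinate], 2 mol%), toluene, −40 → 0 °C, slow addition of 9; then Et3N (1 equiv), 23 °C
Reagents that add atoms: none
Why: The dirhodium carboxylate should expel N2 from 9 to give an electrophilic aryl(acyl) rhodium carbene at C3, which inserts into one benzylic C–H bond of an ortho 4-benzyloxybenzyl ether through a three-centre, hydride-transfer-like transition state, forming C2–C3 and releasing the catalyst. The closest known reactions are the chromanone-forming C–H insertions of 2-alkoxyphenyl α-diazoketones under chiral dirhodium carboxylates and the enantioselective insertion of aryl diazo compounds into ArO–CH2Ar bonds with this catalyst family. Ring C (O1–C2–C3–C4–C4a–C8a) is closed as a six-membered ring by 1,6-insertion, the carbene carbon bonding to the sixth atom of the chain while the hydrogen passes to C3. C2 is set by the chiral catalyst, which selects one of the two benzylic hydrogens (remote C2'' is only a matched or mismatched bystander), and C3 is set by thermodynamics, because Et3N epimerises the kinetic cis isomer 10 through the enol at the acidic C3–H to the trans isomer 11 with both aryl groups equatorial. The step needs site selectivity for this C–H bond over oxonium-ylide formation at the ether oxygen and over other C–H bonds; it is secured by the oxygen- and p-alkoxyaryl-activated CH2, by the symmetry of ring A (both ortho ethers are equivalent and the spare groups merely protect O5 and O7), by the absence of any C–H α to oxygen on the 7''-O-silyl group, and by ring F, which holds C2''–H where insertion would require a bridged ring across aromatic C8a''.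

Step 7
Reactants: 11 the protected trans-biflavanone from step 6
Product: 12 (2R,3S)-5,7-bis[(4-benzyloxybenzyl)oxy]-2-(4-benzyloxyphenyl)-3-[(2S)-5,7-dihydroxy-2-(4-methoxyphenyl)-4-oxochroman-8-yl]chroman-4-one
Conditions: HF·pyridine, pyridine, THF, 0 → 23 °C
Reagents that add atoms: none
Why: Fluoride cleavage of the two aryl silyl ethers under buffered acidic conditions should free the ring D phenols without the phenoxide-driven ring opening that would scramble C2, C3 or C2''; benzyl-type ethers and the aryl methyl ether are inert.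

Step 8
Reactants: 12 the pentabenzylated biflavanone from step 7
Product: 13 (2R,3S)-5,7-dihydroxy-2-(4-hydroxyphenyl)-3-[(2S)-5,7-dihydroxy-2-(4-methoxyphenyl)-4-oxochroman-8-yl]chroman-4-one (target)
Conditions: H2 (1 atm), 10% Pd/C, EtOAc–MeOH (1:1), 23 °C
Reagents that add atoms: none
Why: Catalytic hydrogenolysis at neutral pH should cleave the three O-benzyl groups and the two 4-oxybenzyl aryl ethers, whereas the cyclic benzylic C–O bonds of both chromanones react much more slowly and the chelated ketones and the methyl ether are inert, so all three stereocentres persist.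

Compound list
1 | 2,4,6-trihydroxyacetophenone | CC(=O)c1c(O)cc(O)cc1O | starting material
2 | 4-(benzyloxy)benzyl chloride | ClCc1ccc(OCc2ccccc2)cc1 | starting material
3 | 1-{2,4,6-tris[(4-benzyloxybenzyl)oxy]phenyl}ethanone | CC(=O)c1c(OCc2ccc(OCc3ccccc3)cc2)cc(OCc2ccc(OCc3ccccc3)cc2)cc1OCc1ccc(OCc2ccccc2)cc1 | intermediate
4 | (2S)-isosakuranetin, (2S)-5,7-dihydroxy-2-(4-methoxyphenyl)chroman-4-one | COc1ccc([C@@H]2CC(=O)c3c(O)cc(O)cc3O2)cc1 | starting material
5 | (2S)-5,7-bis(tert-butyldimethylsilyloxy)-2-(4-methoxyphenyl)chroman-4-one | COc1ccc([C@@H]2CC(=O)c3c(O[Si](C)(C)C(C)(C)C)cc(O[Si](C)(C)C(C)(C)C)cc3O2)cc1 | intermediate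
6 | (2S)-5,7-bis(tert-butyldimethylsilyloxy)-8-iodo-2-(4-methoxyphenyl)chroman-4-one | COc1ccc([C@@H]2CC(=O)c3c(O[Si](C)(C)C(C)(C)C)cc(O[Si](C)(C)C(C)(C)C)c(I)c3O2)cc1 | intermediate
7 | chlorozinc enolate of ketone 3 | C=C(O[Zn]Cl)c1c(OCc2ccc(OCc3ccccc3)cc2)cc(OCc2ccc(OCc3ccccc3)cc2)cc1OCc1ccc(OCc2ccccc2)cc1 | intermediate
8 | 2-[(2S)-5,7-bis(tert-butyldimethylsilyloxy)-2-(4-methoxyphenyl)-4-oxochroman-8-yl]-1-{2,4,6-tris[(4-benzyloxybenzyl)oxy]phenyl}ethanone | COc1ccc([C@@H]2CC(=O)c3c(O[Si](C)(C)C(C)(C)C)cc(O[Si](C)(C)C(C)(C)C)c(CC(=O)c4c(OCc5ccc(OCc6ccccc6)cc5)cc(OCc5ccc(OCc6ccccc6)cc5)cc4OCc4ccc(OCc5ccccc5)cc4)c3O2)cc1 | intermediate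
9 | 2-[(2S)-5,7-bis(tert-butyldimethylsilyloxy)-2-(4-methoxyphenyl)-4-oxochroman-8-yl]-2-diazo-1-{2,4,6-tris[(4-benzyloxybenzyl)oxy]phenyl}ethanone | COc1ccc([C@@H]2CC(=O)c3c(O[Si](C)(C)C(C)(C)C)cc(O[Si](C)(C)C(C)(C)C)c(C(=[N+]=[N-])C(=O)c4c(OCc5ccc(OCc6ccccc6)cc5)cc(OCc5ccc(OCc6ccccc6)cc5)cc4OCc4ccc(OCc5ccccc5)cc4)c3O2)cc1 | intermediate
10 | (2R,3R)-3-[(2S)-5,7-bis(tert-butyldimethylsilyloxy)-2-(4-methoxyphenyl)-4-oxochroman-8-yl]-5,7-bis[(4-benzyloxybenzyl)oxy]-2-(4-benzyloxyphenyl)chroman-4-one (2,3-cis) | COc1ccc([C@@H]2CC(=O)c3c(O[Si](C)(C)C(C)(C)C)cc(O[Si](C)(C)C(C)(C)C)c([C@H]4C(=O)c5c(OCc6ccc(OCc7ccccc7)cc6)cc(OCc6ccc(OCc7ccccc7)cc6)cc5O[C@H]4c4ccc(OCc5ccccc5)cc4)c3O2)cc1 | intermediate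
11 | (2R,3S)-3-[(2S)-5,7-bis(tert-butyldimethylsilyloxy)-2-(4-methoxyphenyl)-4-oxochroman-8-yl]-5,7-bis[(4-benzyloxybenzyl)oxy]-2-(4-benzyloxyphenyl)chroman-4-one (2,3-trans) | COc1ccc([C@@H]2CC(=O)c3c(O[Si](C)(C)C(C)(C)C)cc(O[Si](C)(C)C(C)(C)C)c([C@@H]4C(=O)c5c(OCc6ccc(OCc7ccccc7)cc6)cc(OCc6ccc(OCc7ccccc7)cc6)cc5O[C@H]4c4ccc(OCc5ccccc5)cc4)c3O2)cc1 | intermediate
12 | (2R,3S)-5,7-bis[(4-benzyloxybenzyl)oxy]-2-(4-benzyloxyphenyl)-3-[(2S)-5,7-dihydroxy-2-(4-methoxyphenyl)-4-oxochroman-8-yl]chroman-4-one | COc1ccc([C@@H]2CC(=O)c3c(O)cc(O)c([C@@H]4C(=O)c5c(OCc6ccc(OCc7ccccc7)cc6)cc(OCc6ccc(OCc7ccccc7)cc6)cc5O[C@H]4c4ccc(OCc5ccccc5)cc4)c3O2)cc1 | intermediate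
13 | (2R,3S)-5,7-dihydroxy-2-(4-hydroxyphenyl)-3-[(2S)-5,7-dihydroxy-2-(4-methoxyphenyl)-4-oxochroman-8-yl]chroman-4-one | COc1ccc([C@@H]2CC(=O)c3c(O)cc(O)c([C@@H]4C(=O)c5c(O)cc(O)cc5O[C@H]4c4ccc(O)cc4)c3O2)cc1 | target

Total step count: 8
Longest linear sequence: 7 steps (steps 2 to 8, from 4)

Steps most likely to fail

Step 6. The ring A ether oxygen may attack the carbenoid to give a five-membered oxonium ylide that collapses by benzyl shift instead of C–H insertion, or the catalyst may discriminate poorly between the two benzylic hydrogens. The fallback sets out from deoxybenzoin 8 and comes back at 11, replacing steps 5 and 6 by an oxidative C–H cyclisation without carbene chemistry. Treatment of 8 with DDQ (1.2 equiv), 2,6-dichloropyridine, LiClO4 and 4 Å molecular sieves in 1,2-dichloroethane at 0 → 23 °C should abstract hydride from the electron-rich benzylic ether. The resulting aryl-stabilised oxocarbenium ion should be captured by the enol of the neighbouring deoxybenzoin, which forms the same C2–C3 bond by 6-endo closure under thermodynamic trans control. Without catalyst control at C2 this would give 11 together with its (2S,3R)-configured trans diastereomer F1; the two differ in their relation to C2'' and would be separated by chromatography.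

Step 4. Oxidative addition and transmetalation at the di-ortho-substituted, electron-rich iodide may be slow, and proton transfer may consume the enolate before coupling. The fallback sets out from ketone 3 and iodide 6 and comes back at 9, bypassing 8 and step 5. Detrifluoroacetylative diazo transfer on 3 (LiN(SiMe3)2, THF, −78 °C; CF3CO2CH2CF3; then MsN3, Et3N, H2O, MeCN) should give, through the trifluoroacetyl diketone F2, the diazomethyl ketone F3. Palladium-catalysed C–H arylation of the acyldiazomethane F3 with 6 (Pd(PPh3)4, Ag2CO3, Et3N, toluene, 23 °C) keeps the diazo group and should deliver 9 directly, with no strong base touching unit 2.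

Step 8. Over-reduction may open the benzylic C2–O1 bond of ring C once the 4'-hydroxyl is free, or the 4-hydroxybenzyl ethers may be cleaved incompletely. The fallback sets out from 12 and comes back at 13: BCl3 with pentamethylbenzene as cation scavenger in CH2Cl2 at −78 °C should cleave the benzyl and 4-oxybenzyl aryl ethers by Lewis-acid ionisation instead of hydrogenation. The methyl ether on ring E, remote from any carbonyl, should survive at this temperature; no new compound is formed.

Further compounds
F1 | step 6 | (2S,3R)-3-[(2S)-5,7-bis(tert-butyldimethylsilyloxy)-2-(4-methoxyphenyl)-4-oxochroman-8-yl]-5,7-bis[(4-benzyloxybenzyl)oxy]-2-(4-benzyloxyphenyl)chroman-4-one | COc1ccc([C@@H]2CC(=O)c3c(O[Si](C)(C)C(C)(C)C)cc(O[Si](C)(C)C(C)(C)C)c([C@H]4C(=O)c5c(OCc6ccc(OCc7ccccc7)cc6)cc(OCc6ccc(OCc7ccccc7)cc6)cc5O[C@@H]4c4ccc(OCc5ccccc5)cc4)c3O2)cc1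
F2 | step 4 | 4,4,4-trifluoro-1-{2,4,6-tris[(4-benzyloxybenzyl)oxy]phenyl}butane-1,3-dione | O=C(CC(=O)C(F)(F)F)c1c(OCc2ccc(OCc3ccccc3)cc2)cc(OCc2ccc(OCc3ccccc3)cc2)cc1OCc1ccc(OCc2ccccc2)cc1
F3 | step 4 | 2-diazo-1-{2,4,6-tris[(4-benzyloxybenzyl)oxy]phenyl}ethanone | [N-]=[N+]=CC(=O)c1c(OCc2ccc(OCc3ccccc3)cc2)cc(OCc2ccc(OCc3ccccc3)cc2)cc1OCc1ccc(OCc2ccccc2)cc1
F0 | step 8 | none | none
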